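**Retrosynthetic overview**
1. Target 13 ⇒ (3S)-β-hydroxy ketone 10 + acetaldehyde: an Evans–Tishchenko reduction creates the C5 carbinol anti to C3 and places the acetate on O3 in the same step.
2. 10 ⇒ Weinreb amide 7 + pentylmagnesium bromide; 7 ⇒ (S)-β-hydroxy ester 6 ⇒ β-keto ester 5 (asymmetric hydrogenation sets C3).
3. 5 ⇒ key C3–C4 bond by crossed Claisen condensation of acid chloride 2 (from acid 1) with the lithium enolate of ethyl acetate.
4. Rings: none is formed; the only ring, the dimethoxybenzene, is bought in acid 1.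

Assumption: the SMILES is read as (3S,5S)-1-(3,4-dimethoxyphenyl)-5-hydroxydecan-3-yl acetate, the 1,3-anti diol acetylated at O3 (decane numbering: C1 benzylic CH2, C3 acetoxy carbon, C5 hydroxy carbon).
Convention: building blocks whose carbon ends up in the target are numbered and stand under Reactants and again under "Reagents that add atoms"; other atom-donating reagents are given there by name and SMILES only.

**Route**

Step 1
Reactants: 1 3-(3,4-dimethoxyphenyl)propanoic acid
Product: 2 3-(3,4-dimethoxyphenyl)propanoyl chloride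
Conditions: (COCl)2 (1.3 equiv), DMF (cat.), CH2Cl2, 0 °C to rt; evaporate, use crude
Reagents that add atoms: oxalyl chloride, ClC(=O)C(Cl)=O
Why: DMF-catalysed acid chloride formation is essentially quantitative for a simple alkanoic acid, gives only gaseous by-products, and leaves the dimethoxyarene untouched because no Lewis acid is present.

Step 2
Reactants: 2 3-(3,4-dimethoxyphenyl)propanoyl chloride; 3 ethyl acetate
Product: 5 ethyl 5-(3,4-dimethoxyphenyl)-3-oxopentanoate, via lithium enolate of ethyl acetate 4 (not isolated)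
Conditions: 3 (2.2 equiv), LiN(SiMe3)2 (2.2 equiv), THF, −78 °C, 30 min; then 2 (1.0 equiv), −78 °C, 1 h; 1 M HCl
Reagents that add atoms: ethyl acetate (3), CCOC(C)=O
Why: In this crossed Claisen condensation the preformed ester enolate is C-acylated by the acid chloride at −78 °C, and the second equivalent of enolate deprotonates the β-keto ester as it forms, which prevents double acylation.

Step 3
Reactants: 5 ethyl 5-(3,4-dimethoxyphenyl)-3-oxopentanoate
Product: 6 ethyl (3S)-5-(3,4-dimethoxyphenyl)-3-hydroxypentanoate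
Conditions: H2 (10 bar), [RuCl(p-cymene)((S)-BINAP)]Cl (0.5 mol %), degassed EtOH, 80 °C
Reagents that add atoms: none
Why: In this Noyori asymmetric hydrogenation the ester carbonyl chelates ruthenium and the (S)-BINAP ligand directs hydride to one ketone face, giving the (S)-carbinol at C3 (the same sense by which (R)-BINAP gives methyl (R)-3-hydroxybutanoate), typically in at least 97% ee.

Step 4
Reactants: 6 ethyl (3S)-5-(3,4-dimethoxyphenyl)-3-hydroxypentanoate
Product: 7 (3S)-5-(3,4-dimethoxyphenyl)-3-hydroxy-N-methoxy-N-methylpentanamide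
Conditions: MeNHOMe·HCl (3 equiv), iPrMgCl (7 equiv), THF, −20 to 0 °C; aq. NH4Cl
Reagents that add atoms: N,O-dimethylhydroxylamine hydrochloride, CNOC.Cl
Why: Weinreb amide formation by aminolysis of the ethyl ester with ClMgN(OMe)Me proceeds at low temperature while the hydroxyl sits as an inert magnesium alkoxide, so C3 is not touched.

Step 5
Reactants: 7 (3S)-5-(3,4-dimethoxyphenyl)-3-hydroxy-N-methoxy-N-methylpentanamide; 8 pentylmagnesium bromide
Product: 10 (3S)-1-(3,4-dimethoxyphenyl)-3-hydroxydecan-5-one, via tetrahedral magnesium adduct 9 (not isolated)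
Conditions: 8 (3.5 equiv), THF, 0 °C to rt; aq. NH4Cl, 0 °C
Reagents that add atoms: pentylmagnesium bromide (8), CCCCC[Mg]Br
Why: In this Weinreb ketone synthesis the first equivalent of Grignard reagent deprotonates the hydroxyl and the next adds once to give a stable N-methoxy chelate that releases the ketone only on work-up, so neither over-addition nor retro-aldol can occur.

Step 6
Reactants: 10 (3S)-1-(3,4-dimethoxyphenyl)-3-hydroxydecan-5-one; 11 acetaldehyde
Product: 13 (3S,5S)-1-(3,4-dimethoxyphenyl)-5-hydroxydecan-3-yl acetate, via samarium hemiacetal 12 (not isolated)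
Conditions: 11 (6 equiv, freshly distilled), SmI2 (0.3 equiv), THF, −10 °C, 1 h; aq. NaHCO3 as soon as 10 is consumed
Reagents that add atoms: acetaldehyde (11), CC=O
Why: In this Evans–Tishchenko reduction the C3 hydroxyl forms a hemiacetal with acetaldehyde on the trivalent samarium catalyst generated from SmI2, and its hydride is delivered intramolecularly through a chair-like bicyclic transition state to the C5 ketone, which sets the 1,3-anti (5S) carbinol with high selectivity and leaves the oxidized hemiacetal as the acetate on O3.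

**Compound list**
1 | 3-(3,4-dimethoxyphenyl)propanoic acid | OC(=O)CCc1ccc(OC)c(OC)c1 | starting material
2 | 3-(3,4-dimethoxyphenyl)propanoyl chloride | ClC(=O)CCc1ccc(OC)c(OC)c1 | intermediate
3 | ethyl acetate | CCOC(C)=O | starting material
4 | lithium enolate of ethyl acetate (1-ethoxyethenyloxylithium; not isolated) | C=C(O[Li])OCC | intermediate
5 | ethyl 5-(3,4-dimethoxyphenyl)-3-oxopentanoate | CCOC(=O)CC(=O)CCc1ccc(OC)c(OC)c1 | intermediate
6 | ethyl (3S)-5-(3,4-dimethoxyphenyl)-3-hydroxypentanoate | CCOC(=O)C[C@@H](O)CCc1ccc(OC)c(OC)c1 | intermediate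
7 | (3S)-5-(3,4-dimethoxyphenyl)-3-hydroxy-N-methoxy-N-methylpentanamide | CON(C)C(=O)C[C@@H](O)CCc1ccc(OC)c(OC)c1 | intermediate
8 | pentylmagnesium bromide | CCCCC[Mg]Br | starting material
9 | tetrahedral magnesium adduct: bis(bromomagnesium) alkoxide of (3S)-1-(3,4-dimethoxyphenyl)-5-[methoxy(methyl)amino]decane-3,5-diol (C5 not defined; not isolated) | CCCCCC(O[Mg]Br)(C[C@@H](O[Mg]Br)CCc1ccc(OC)c(OC)c1)N(C)OC | intermediate
10 | (3S)-1-(3,4-dimethoxyphenyl)-3-hydroxydecan-5-one | CCCCCC(=O)C[C@@H](O)CCc1ccc(OC)c(OC)c1 | intermediate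
11 | acetaldehyde | CC=O | starting material
12 | samarium hemiacetal: (3S)-1-(3,4-dimethoxyphenyl)-3-(1-hydroxyethoxy)decan-5-one, held as its samarium alkoxide (hemiacetal carbon not defined; not isolated; SMILES of the neutral hemiacetal) | CCCCCC(=O)C[C@H](CCc1ccc(OC)c(OC)c1)OC(C)O | intermediate
13 | (3S,5S)-1-(3,4-dimethoxyphenyl)-5-hydroxydecan-3-yl acetate (CNP0382730.1) | CCCCC[C@H](O)C[C@H](CCc1ccc(OC)c(OC)c1)OC(C)=O | target

**Totals and weak points**
Total step count: 6. Longest linear sequence: 6 steps (1 → 2 → 5 → 6 → 7 → 10 → 13).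

Most likely to fail, in order:

Step 6 (Evans–Tishchenko with acetaldehyde). The risks are acetate migration between O3 and O5 on the Lewis-acidic samarium, which would give a regioisomer that is hard to separate, self-reaction of the volatile aldehyde, and retro-aldol of 10. The fallback sets out from 10 and installs a non-migrating ester first. Evans–Tishchenko reduction with benzaldehyde (SmI2 cat., THF, −10 °C) gives (3S,5S)-1-(3,4-dimethoxyphenyl)-5-hydroxydecan-3-yl benzoate F1. Silylation of the C5 hydroxyl (TBSOTf, 2,6-lutidine, CH2Cl2, −78 °C) gives (3S,5S)-5-(tert-butyldimethylsilyloxy)-1-(3,4-dimethoxyphenyl)decan-3-yl benzoate F2. Reductive removal of the benzoate (iBu2AlH, CH2Cl2, −78 °C) gives (3S,5S)-5-(tert-butyldimethylsilyloxy)-1-(3,4-dimethoxyphenyl)decan-3-ol F3. Acetylation (Ac2O, pyridine, DMAP, CH2Cl2, rt) gives (3S,5S)-5-(tert-butyldimethylsilyloxy)-1-(3,4-dimethoxyphenyl)decan-3-yl acetate F4. HF·pyridine in THF at 0 °C then removes the silyl group under acidic conditions that do not move the acetate, and the sequence comes back to the route at 13.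

Step 5 (Grignard addition to the unprotected β-hydroxy Weinreb amide). The magnesium alkoxide may make the addition sluggish or promote enolization or elimination. The fallback sets out from 7 and masks the hydroxyl. TESCl and imidazole in DMF give (3S)-5-(3,4-dimethoxyphenyl)-N-methoxy-N-methyl-3-(triethylsilyloxy)pentanamide F5. Pentylmagnesium bromide (1.5 equiv, THF, 0 °C) then gives (3S)-1-(3,4-dimethoxyphenyl)-3-(triethylsilyloxy)decan-5-one F6. Mild acid (AcOH/THF/H2O 3:1:1, rt) cleaves the silyl ether without β-elimination, and the sequence comes back to the route at 10.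

Step 2 (crossed Claisen with an enolizable acid chloride). O-acylation, ketene formation or double acylation could lower the yield. The fallback sets out from 2 and uses a malonate-type acceptor. Meldrum's acid and pyridine in CH2Cl2 at 0 °C give 5-[3-(3,4-dimethoxyphenyl)-1-hydroxypropylidene]-2,2-dimethyl-1,3-dioxane-4,6-dione F7. Refluxing F7 in ethanol opens the dioxanedione and decarboxylates it, and the sequence comes back to the route at 5.

**Further compounds**
F1 | step 6 | (3S,5S)-1-(3,4-dimethoxyphenyl)-5-hydroxydecan-3-yl benzoate | CCCCC[C@H](O)C[C@H](CCc1ccc(OC)c(OC)c1)OC(=O)c1ccccc1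
F2 | step 6 | (3S,5S)-5-(tert-butyldimethylsilyloxy)-1-(3,4-dimethoxyphenyl)decan-3-yl benzoate | CCCCC[C@H](O[Si](C)(C)C(C)(C)C)C[C@H](CCc1ccc(OC)c(OC)c1)OC(=O)c1ccccc1
F3 | step 6 | (3S,5S)-5-(tert-butyldimethylsilyloxy)-1-(3,4-dimethoxyphenyl)decan-3-ol | CCCCC[C@H](O[Si](C)(C)C(C)(C)C)C[C@H](CCc1ccc(OC)c(OC)c1)O
F4 | step 6 | (3S,5S)-5-(tert-butyldimethylsilyloxy)-1-(3,4-dimethoxyphenyl)decan-3-yl acetate | CCCCC[C@H](O[Si](C)(C)C(C)(C)C)C[C@H](CCc1ccc(OC)c(OC)c1)OC(C)=O
F5 | step 5 | (3S)-5-(3,4-dimethoxyphenyl)-N-methoxy-N-methyl-3-(triethylsilyloxy)pentanamide | CON(C)C(=O)C[C@@H](O[Si](CC)(CC)CC)CCc1ccc(OC)c(OC)c1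
F6 | step 5 | (3S)-1-(3,4-dimethoxyphenyl)-3-(triethylsilyloxy)decan-5-one | CCCCCC(=O)C[C@@H](O[Si](CC)(CC)CC)CCc1ccc(OC)c(OC)c1
F7 | step 2 | 5-[3-(3,4-dimethoxyphenyl)-1-hydroxypropylidene]-2,2-dimethyl-1,3-dioxane-4,6-dione | CC1(C)OC(=O)C(=C(O)CCc2ccc(OC)c(OC)c2)C(=O)O1
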